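Each half of the C2-symmetric target is a 4-alkenylcyclohex-3-en-1-ol. Its ring is cut at two bonds: C1–C2, joining the carbinol carbon to the methyl-bearing quaternary carbon, and the ring olefin C3=C4. A one-flask asymmetric allylboration/ring-closing enyne metathesis makes both: pent-4-ynal and an (E)-6,7-epoxygeranyl boronate first form the C1–C2 bond, setting both ring stereocentres from catalyst and olefin geometry, and the liberated vinyl group then closes onto the alkyne. The step exploits the homoallylic alcohol C1(OH)–C2–C3=C4 and the ring-olefin/exocyclic-vinyl 1,3-diene. Cross-metathesis with vinylboronate and oxidative homocoupling of two like-polarised carbons then assemble the (E,E)-tetraene.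

Key step: step 3

Remark: pent-4-ynal is treated as a purchasable aldehyde (it is otherwise one oxidation away from pent-4-yn-1-ol) and would be used freshly distilled.

Step 1
Reactants: 1 geranyl acetate, (2E)-3,7-dimethylocta-2,6-dien-1-yl acetate
Product: 2 (2E)-5-[(2R)-3,3-dimethyloxiran-2-yl]-3-methylpent-2-en-1-yl acetate ((R)-6,7-epoxygeranyl acetate)
Conditions: D-fructose-derived Shi ketone (30 mol %), Oxone (2KHSO5·KHSO4·K2SO4, limiting), K2CO3, Bu4NHSO4, MeCN/dimethoxymethane/aq. Na2B4O7 buffer, 0 °C
Reagents that add atoms: Oxone (potassium peroxymonosulfate, KHSO5), [K+].[O-]S(=O)(=O)OO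
Why: Shi asymmetric epoxidation, in which the chiral dioxirane transfers oxygen through a spiro transition state to the electron-rich 6,7-olefin and is expected to give the (R)-epoxide, while the 2,3-olefin is deactivated by the allylic acetate.

Step 2
Reactants: 2 (R)-6,7-epoxygeranyl acetate
Product: 3 2-[(2E)-5-[(2R)-3,3-dimethyloxiran-2-yl]-3-methylpent-2-en-1-yl]-4,4,5,5-tetramethyl-1,3,2-dioxaborolane (the (E)-allyl pinacol boronate)
Conditions: B2pin2, Ni(cod)2 (5 mol %), PCy3 (5 mol %), EtOAc, rt
Reagents that add atoms: bis(pinacolato)diboron, CC1(C)OB(OC1(C)C)B1OC(C)(C)C(C)(C)O1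
Why: Nickel-catalysed allylic borylation (Miyaura-type, via a π-allylnickel intermediate and B–B transmetalation) should give the linear allylboronate with the (E)-trisubstituted olefin intact, the isolated epoxide being inert to zerovalent nickel at room temperature.

Step 3
Reactants: 3 the (E)-allyl pinacol boronate; 4 pent-4-ynal
Product: 7 (1R,2S)-2-[2-[(2R)-3,3-dimethyloxiran-2-yl]ethyl]-4-ethenyl-2-methylcyclohex-3-en-1-ol, via enyne borate 5 (not isolated), via cyclised borate 6 (not isolated)
Conditions: (S)-TRIP phosphoric acid [(S)-3,3'-bis(2,4,6-triisopropylphenyl)-1,1'-binaphthyl-2,2'-diyl hydrogen phosphate] (5 mol %), 4 Å MS, toluene, −30 °C; then second-generation Grubbs catalyst RuCl2(=CHPh)(PCy3)(H2IMes) (7 mol %), C2H4 (1 atm), 70 °C, same flask; aq. NaHCO3 work-up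
Reagents that add atoms: none
Why: The chiral phosphoric acid hydrogen-bonds to a boronate oxygen and to the formyl hydrogen, so the aldehyde carbon of 4 and the γ-carbon of 3 join through a closed six-membered chair transition state (catalytic asymmetric allylboration), which forms the carbinol–quaternary C–C bond and unmasks a vinyl group on the quaternary carbon. In the same flask the ruthenium methylidene adds to the terminal alkyne to give a vinylcarbene that undergoes [2+2] cycloaddition and cycloreversion with that vinyl group, so the ring C=C bond is created between the vinyl CH and the internal alkyne carbon and the former alkyne CH becomes the exocyclic vinyl group. The closest known reaction types are the phosphoric-acid-catalysed allylboration of aldehydes with γ,γ-disubstituted allyl pinacol boronates and the ring-closing enyne metathesis of 1,7-enynes under ethene, here run in tandem. The one ring is closed in the exo mode of enyne metathesis to a six-membered 1-vinylcyclohexene (ring-closing diene metathesis of the ethene cross-metathesis product leads to the same ring). The carbinol centre is set by the (S)-catalyst, expected to direct the allyl unit to the Si face of the aldehyde, and the quaternary centre by the (E)-geometry of 3, whose epoxide-bearing chain sits pseudo-equatorial in the chair and therefore ends cis to the hydroxyl on the ring, the remote epoxide centre playing no part. The step needs γ- over α-attack (secured by the cyclic boron-to-oxygen transition state), suppression of the uncatalysed background (low temperature) and chemoselective metathesis (the chain from 3 carries no other olefin, and epoxide and borate are inert to ruthenium carbenes).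

Step 4
Reactants: 7 the vinylcyclohexenol; 8 2-ethenyl-4,4,5,5-tetramethyl-1,3,2-dioxaborolane (vinylboronic acid pinacol ester)
Product: 9 (1R,2S)-2-[2-[(2R)-3,3-dimethyloxiran-2-yl]ethyl]-2-methyl-4-[(E)-2-(4,4,5,5-tetramethyl-1,3,2-dioxaborolan-2-yl)ethenyl]cyclohex-3-en-1-ol
Conditions: 8 (4 equiv), second-generation Hoveyda–Grubbs catalyst RuCl2(=CH-C6H4-2-OiPr)(H2IMes) (7 mol %), CH2Cl2, 40 °C
Reagents that add atoms: none
Why: Olefin cross-metathesis should engage only the monosubstituted terminus of the diene (the ring olefin is trisubstituted and flanked by the quaternary carbon) and, the vinylboronate being a slow homodimeriser, should give the (E)-dienylboronate under thermodynamic control.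

Step 5
Reactants: 9 the (E)-dienylboronate (two equivalents)
Product: 10 (1R,1'R,2S,2'S)-4,4'-[(1E,3E)-buta-1,3-diene-1,4-diyl]bis[2-[2-[(2R)-3,3-dimethyloxiran-2-yl]ethyl]-2-methylcyclohex-3-en-1-ol], the target
Conditions: Pd(OAc)2 (5 mol %), K2CO3, air, acetone/H2O, rt
Reagents that add atoms: none
Why: Palladium-catalysed aerobic oxidative homocoupling of an alkenylboronate (double transmetalation to divalent palladium, reductive elimination with retention of both (E)-olefins, reoxidation of zerovalent palladium by O2) joins the two boron-bearing carbons, two carbons of like polarity, and the statistical pairing of two enantioenriched halves should raise the enantiomeric purity of the C2-symmetric product.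

Compound list
1 | geranyl acetate, (2E)-3,7-dimethylocta-2,6-dien-1-yl acetate | CC(C)=CCC/C(C)=C/COC(C)=O | starting material
2 | (2E)-5-[(2R)-3,3-dimethyloxiran-2-yl]-3-methylpent-2-en-1-yl acetate | CC1(C)O[C@@H]1CC/C(C)=C/COC(C)=O | intermediate
3 | 2-[(2E)-5-[(2R)-3,3-dimethyloxiran-2-yl]-3-methylpent-2-en-1-yl]-4,4,5,5-tetramethyl-1,3,2-dioxaborolane | CC1(C)O[C@@H]1CC/C(C)=C/CB1OC(C)(C)C(C)(C)O1 | intermediate
4 | pent-4-ynal | C#CCCC=O | starting material
5 | pinacol borate of (3S,4R)-3-[2-[(2R)-3,3-dimethyloxiran-2-yl]ethyl]-3-methyloct-1-en-7-yn-4-ol | CC1(C)O[C@@H]1CC[C@@](C)(C=C)[C@H](OB1OC(C)(C)C(C)(C)O1)CCC#C | intermediate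
6 | pinacol borate of 7 | CC1(C)O[C@@H]1CC[C@@]1(C)C=C(C=C)CC[C@H]1OB1OC(C)(C)C(C)(C)O1 | intermediate
7 | (1R,2S)-2-[2-[(2R)-3,3-dimethyloxiran-2-yl]ethyl]-4-ethenyl-2-methylcyclohex-3-en-1-ol | CC1(C)O[C@@H]1CC[C@@]1(C)C=C(C=C)CC[C@H]1O | intermediate
8 | 2-ethenyl-4,4,5,5-tetramethyl-1,3,2-dioxaborolane | C=CB1OC(C)(C)C(C)(C)O1 | starting material
9 | (1R,2S)-2-[2-[(2R)-3,3-dimethyloxiran-2-yl]ethyl]-2-methyl-4-[(E)-2-(4,4,5,5-tetramethyl-1,3,2-dioxaborolan-2-yl)ethenyl]cyclohex-3-en-1-ol | CC1(C)O[C@@H]1CC[C@@]1(C)C=C(/C=C/B2OC(C)(C)C(C)(C)O2)CC[C@H]1O | intermediate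
10 | (1R,1'R,2S,2'S)-4,4'-[(1E,3E)-buta-1,3-diene-1,4-diyl]bis[2-[2-[(2R)-3,3-dimethyloxiran-2-yl]ethyl]-2-methylcyclohex-3-en-1-ol] | CC1(C)O[C@@H]1CC[C@@]1(C)C=C(/C=C/C=C/C2=C[C@](C)(CC[C@H]3OC3(C)C)[C@H](O)CC2)CC[C@H]1O | target

Total step count: 5. Longest linear sequence: 5 steps (1 → 2 → 3 → 7 → 9 → 10).

Steps most likely to fail: step 3, step 4, step 5.

Step 3. The acid-catalysed pathway may be outrun by the uncatalysed allylboration of this slow γ,γ-disubstituted boronate, which would cost facial selectivity at the aldehyde. The acid may also open the trisubstituted epoxide. The fallback gives up catalyst control and separates covalent diastereomers instead. It sets out from 3 and 4. The same one-flask sequence is run without the phosphoric acid (toluene, 40 °C, then the ruthenium catalyst and ethene). The chair transition state still fixes the relative configuration of carbinol and quaternary carbon, so only two series should form. One is 5, 6 and 7. The other is the mirror-image ring series, each still carrying the (R)-epoxide: the pinacol borate of the (3R,4S)-enynol F1, the cyclised pinacol borate F2 and the (1S,2R)-alcohol F3. The alcohol mixture is esterified with (S)-2-methoxy-2-phenylacetic acid (DCC, DMAP, CH2Cl2). This gives the (S)-O-methylmandelate of 7 F4 and the (S)-O-methylmandelate of the (1S,2R)-alcohol F5, which are separated by chromatography or crystallisation. LiOH in THF/H2O then releases 7 from F4, and the route resumes at 7.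

Step 4. Metathesis of the conjugated diene may be unselective (attack at the ring olefin, secondary metathesis of the product, erosion of the E geometry), or the catalyst may be sequestered as a chelated vinylcarbene. The fallback replaces metathesis by oxidative cleavage and carbonyl olefination. It sets out from 7. Lemieux–Johnson oxidation (OsO4 cat., NaIO4, 2,6-lutidine, dioxane/H2O) should cleave only the unhindered monosubstituted olefin. This gives (3S,4R)-3-[2-[(2R)-3,3-dimethyloxiran-2-yl]ethyl]-4-hydroxy-3-methylcyclohex-1-ene-1-carbaldehyde F6. Boron–Wittig olefination of this enal with lithiated bis(pinacolboryl)methane (CH2(Bpin)2, LiTMP, THF, −78 °C to rt, excess to cover the free hydroxyl) should give the (E)-alkenylboronate, and the route resumes at 9.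

Step 5. The dienylboronate may protodeboronate, and the polyene may degrade oxidatively under aerobic palladium catalysis. The fallback replaces the oxidative homocoupling by a redox-neutral cross-coupling run without air. It sets out from 9. Half of 9 is converted by ipso-iododeboronation with retention (NIS, MeCN, 0 °C, dark) into (1R,2S)-2-[2-[(2R)-3,3-dimethyloxiran-2-yl]ethyl]-4-[(E)-2-iodoethenyl]-2-methylcyclohex-3-en-1-ol F7. Suzuki–Miyaura coupling of this iodide with the remaining 9 (Pd(PPh3)4, aq. K3PO4, degassed THF, 40 °C) should give the (E,E)-tetraene, and the route ends at 10.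

Further compounds
F1 | step 3 | pinacol borate of (3R,4S)-3-[2-[(2R)-3,3-dimethyloxiran-2-yl]ethyl]-3-methyloct-1-en-7-yn-4-ol | CC1(C)O[C@@H]1CC[C@](C)(C=C)[C@@H](OB1OC(C)(C)C(C)(C)O1)CCC#C
F2 | step 3 | pinacol borate of (1S,2R)-2-[2-[(2R)-3,3-dimethyloxiran-2-yl]ethyl]-4-ethenyl-2-methylcyclohex-3-en-1-ol | CC1(C)O[C@@H]1CC[C@]1(C)C=C(C=C)CC[C@@H]1OB1OC(C)(C)C(C)(C)O1
F3 | step 3 | (1S,2R)-2-[2-[(2R)-3,3-dimethyloxiran-2-yl]ethyl]-4-ethenyl-2-methylcyclohex-3-en-1-ol | CC1(C)O[C@@H]1CC[C@]1(C)C=C(C=C)CC[C@@H]1O
F4 | step 3 | (1R,2S)-2-[2-[(2R)-3,3-dimethyloxiran-2-yl]ethyl]-4-ethenyl-2-methylcyclohex-3-en-1-yl (2S)-2-methoxy-2-phenylacetate | CC1(C)O[C@@H]1CC[C@@]1(C)C=C(C=C)CC[C@H]1OC(=O)[C@@H](OC)c1ccccc1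
F5 | step 3 | (1S,2R)-2-[2-[(2R)-3,3-dimethyloxiran-2-yl]ethyl]-4-ethenyl-2-methylcyclohex-3-en-1-yl (2S)-2-methoxy-2-phenylacetate | CC1(C)O[C@@H]1CC[C@]1(C)C=C(C=C)CC[C@@H]1OC(=O)[C@@H](OC)c1ccccc1
F6 | step 4 | (3S,4R)-3-[2-[(2R)-3,3-dimethyloxiran-2-yl]ethyl]-4-hydroxy-3-methylcyclohex-1-ene-1-carbaldehyde | CC1(C)O[C@@H]1CC[C@@]1(C)C=C(C=O)CC[C@H]1O
F7 | step 5 | (1R,2S)-2-[2-[(2R)-3,3-dimethyloxiran-2-yl]ethyl]-4-[(E)-2-iodoethenyl]-2-methylcyclohex-3-en-1-ol | CC1(C)O[C@@H]1CC[C@@]1(C)C=C(/C=C/I)CC[C@H]1O
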